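**Strategy**

The cyclohexene ring of the target (indene numbering: C3a, C4, C5, C6, C7, C7a, alkene C6=C7) is a Diels–Alder retron whose diene is cut at its central bond. In one flask a Stille coupling joins a trienylstannane (C5, C6 and the styryl diene) to an open-chain iodotrienoic acid (C7, C7a, C1–C3, C3a, C4, CO2H) at C6–C7, and the hexaene formed cyclises by intramolecular Diels–Alder reaction: C4–C5 between the two quaternary carbons and C3a–C7a close both rings, and C6–C7 becomes the ring alkene. The only stereocentre of the precursors, C1, is bought as methyl (R)-3-hydroxy-2-methylpropanoate and relays C3a, C4, C5 and C7a.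

Key step: step 18

Remark: the locants C1 to C7a used for the target are those of the indene skeleton in the name of 30; reagents without a compound number are taken as bought.

**Fragment A (steps 1–10)**

Step 1
Reactants: 1 methyl (R)-3-hydroxy-2-methylpropanoate
Product: 2 methyl (R)-3-[(tert-butyldimethylsilyl)oxy]-2-methylpropanoate
Conditions: TBSCl, imidazole, CH2Cl2, 0 °C to rt
Reagents that add atoms: tert-butyldimethylsilyl chloride, CC(C)(C)[Si](C)(C)Cl
Why: Imidazole-promoted O-silylation of the primary alcohol gives a silyl ether that survives the hydride, organolithium and hydrozirconation steps; the stereocentre is not touched.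

Step 2
Reactants: 2 methyl (R)-3-[(tert-butyldimethylsilyl)oxy]-2-methylpropanoate
Product: 4 (S)-tert-butyldimethyl[(2-methylbut-3-yn-1-yl)oxy]silane, via aldehyde 3 (not isolated)
Conditions: i-Bu2AlH (1.1 equiv), CH2Cl2, −78 °C; then MeOH, K2CO3, dimethyl (1-diazo-2-oxopropyl)phosphonate, −78 °C to rt
Reagents that add atoms: dimethyl (1-diazo-2-oxopropyl)phosphonate, COP(=O)(OC)C(=[N+]=[N-])C(C)=O
Why: Partial reduction of the ester stops at the aluminium hemiacetal, methanol releases aldehyde 3, and Seyferth–Gilbert homologation (Ohira–Bestmann variant) converts it into the terminal alkyne under carbonate conditions mild enough to keep the α-stereocentre.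

Step 3
Reactants: 4 (S)-tert-butyldimethyl[(2-methylbut-3-yn-1-yl)oxy]silane
Product: 6 (S)-tert-butyldimethyl[(2-methylpent-3-yn-1-yl)oxy]silane, via lithium acetylide 5 (not isolated)
Conditions: n-BuLi, THF, −78 °C; then MeI, −78 °C to rt
Reagents that add atoms: iodomethane, CI
Why: Deprotonation of the terminal alkyne and SN2 methylation of the acetylide install the methyl group that becomes the C7 methyl of the target.

Step 4
Reactants: 6 (S)-tert-butyldimethyl[(2-methylpent-3-yn-1-yl)oxy]silane
Product: 8 tert-butyl{[(2S,3E)-4-iodo-2-methylpent-3-en-1-yl]oxy}dimethylsilane, via alkenylzirconocene chloride 7 (not isolated)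
Conditions: Cp2Zr(H)Cl (2.5 equiv), THF, 50 °C; then I2, 0 °C
Reagents that add atoms: iodine, II
Why: Hydrozirconation is a syn addition; with excess reagent and warming the regioisomers equilibrate to the alkenylzirconium with the metal on the less hindered, methyl-bearing carbon, and iodinolysis with retention gives the (E)-iodide.

Step 5
Reactants: 8 tert-butyl{[(2S,3E)-4-iodo-2-methylpent-3-en-1-yl]oxy}dimethylsilane
Product: 9 (2S,3E)-4-iodo-2-methylpent-3-en-1-ol
Conditions: CSA (cat.), MeOH/CH2Cl2, 0 °C
Reagents that add atoms: none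
Why: Acid-catalysed methanolysis transfers the primary silyl group to methanol; the alkenyl iodide is inert.

Step 6
Reactants: 9 (2S,3E)-4-iodo-2-methylpent-3-en-1-ol
Product: 10 (2S,3E)-4-iodo-2-methylpent-3-enal
Conditions: Dess–Martin periodinane, NaHCO3, CH2Cl2, 0 °C; crude aldehyde used at once
Reagents that add atoms: none
Why: Dess–Martin oxidation under buffered conditions gives the β,γ-unsaturated aldehyde without enolisation, so the α-stereocentre and the position of the alkene should be kept.

Step 7
Reactants: 10 (2S,3E)-4-iodo-2-methylpent-3-enal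
Product: 11 ethyl (2Z,4R,5E)-6-iodo-2,4-dimethylhepta-2,5-dienoate
Conditions: ethyl 2-[bis(2,2,2-trifluoroethoxy)phosphoryl]propanoate, KN(SiMe3)2, 18-crown-6, THF, −78 °C
Reagents that add atoms: ethyl 2-[bis(2,2,2-trifluoroethoxy)phosphoryl]propanoate, CCOC(=O)C(C)P(=O)(OCC(F)(F)F)OCC(F)(F)F
Why: Still–Gennari olefination: fast, irreversible collapse of the kinetic adduct of the electron-poor phosphonate gives the (Z)-2-methyl enoate, and at −78 °C addition to the aldehyde should outrun its deprotonation.

Step 8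
Reactants: 11 ethyl (2Z,4R,5E)-6-iodo-2,4-dimethylhepta-2,5-dienoate
Product: 12 (2Z,4R,5E)-6-iodo-2,4-dimethylhepta-2,5-dien-1-ol
Conditions: i-Bu2AlH (2.5 equiv), CH2Cl2, −78 °C
Reagents that add atoms: none
Why: 1,2-Reduction of the conjugated ester to the allylic alcohol; the alkene geometries and the C–I bond are not affected at −78 °C.

Step 9
Reactants: 12 (2Z,4R,5E)-6-iodo-2,4-dimethylhepta-2,5-dien-1-ol
Product: 14 ethyl (2E,4Z,6R,7E)-8-iodo-2,4,6-trimethylnona-2,4,7-trienoate, via enal 13 (not isolated)
Conditions: MnO2 (excess), ethyl 2-(triphenyl-λ5-phosphanylidene)propanoate, CH2Cl2, rt, dark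
Reagents that add atoms: ethyl 2-(triphenyl-λ5-phosphanylidene)propanoate, CCOC(=O)C(C)=P(c1ccccc1)(c1ccccc1)c1ccccc1
Why: Tandem oxidation–Wittig reaction: MnO2 oxidises the allylic alcohol and the stabilised ylide traps the (Z)-enal as it forms, which limits Z to E isomerisation, and gives the new (E)-alkene.

Step 10
Reactants: 14 ethyl (2E,4Z,6R,7E)-8-iodo-2,4,6-trimethylnona-2,4,7-trienoate
Product: 16 (2E,4Z,6R,7E)-8-iodo-2,4,6-trimethylnona-2,4,7-trienoic acid, via lithium carboxylate 15 (not isolated)
Conditions: LiOH, THF/MeOH/H2O, rt; then 1 M HCl, 0 °C, to pH 3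
Reagents that add atoms: lithium hydroxide, [Li+].[OH-]
Why: Saponification is done here on the unhindered conjugated ester, because the same ester on the quaternary C4 of the bicycle would resist hydrolysis; the free acid is also the dienophile activator of the key step.

**Fragment B (steps 11–17)**

Step 11
Reactants: 17 diethyl 2-ethylpropanedioate
Product: 19 diethyl 2-(diiodomethyl)-2-ethylpropanedioate, via sodium enolate 18 (not isolated)
Conditions: NaH, Et2O, reflux; then CHI3, reflux
Reagents that add atoms: triiodomethane, IC(I)I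
Why: Diiodomethylation of a malonate enolate: iodoform and base give diiodocarbene, the enolate traps it at carbon, and protonation gives the quaternary diiodomethyl malonate.

Step 12
Reactants: 19 diethyl 2-(diiodomethyl)-2-ethylpropanedioate
Product: 22 (2E)-2-ethyl-3-iodoprop-2-enoic acid, via dipotassium malonate 20 (not isolated), via potassium iodoacrylate 21 (not isolated)
Conditions: KOH, EtOH/H2O, reflux; then HCl, 0 °C
Reagents that add atoms: potassium hydroxide, [K+].[OH-]
Why: Saponification followed by decarboxylative elimination of iodide (Grob-type fragmentation) should give the 3-iodoacrylate as the (E)-isomer, iodine trans to the carboxylate, as for the lower homologues.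

Step 13
Reactants: 22 (2E)-2-ethyl-3-iodoprop-2-enoic acid
Product: 23 (2E)-2-ethyl-3-iodoprop-2-en-1-ol
Conditions: LiAlH4, Et2O, 0 °C
Reagents that add atoms: none
Why: Hydride reduction of the carboxylic acid to the allylic alcohol at 0 °C, where the alkenyl C–I bond is not attacked.

Step 14
Reactants: 23 (2E)-2-ethyl-3-iodoprop-2-en-1-ol
Product: 24 (2E)-2-ethyl-3-iodoprop-2-enal
Conditions: MnO2, CH2Cl2, rt, dark
Reagents that add atoms: none
Why: Chemoselective allylic oxidation to the enal without change of the alkene geometry.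

Step 15
Reactants: 24 (2E)-2-ethyl-3-iodoprop-2-enal
Product: 25 (2E,4E)-4-ethyl-5-iodo-2-methylpenta-2,4-dienal
Conditions: 2-(triphenyl-λ5-phosphanylidene)propanal, toluene, 80 °C
Reagents that add atoms: 2-(triphenyl-λ5-phosphanylidene)propanal, CC(C=O)=P(c1ccccc1)(c1ccccc1)c1ccccc1
Why: Wittig reaction with the stabilised formyl ylide gives the (E)-trisubstituted enal; the product is more hindered than 24, which limits a second homologation.

Step 16
Reactants: 25 (2E,4E)-4-ethyl-5-iodo-2-methylpenta-2,4-dienal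
Product: 26 [(1E,3E,5E)-5-ethyl-6-iodo-3-methylhexa-1,3,5-trien-1-yl]benzene
Conditions: diethyl benzylphosphonate, NaH, THF, 0 °C to rt
Reagents that add atoms: diethyl benzylphosphonate, CCOP(=O)(Cc1ccccc1)OCC
Why: Horner–Wadsworth–Emmons reaction of the benzylphosphonate anion gives the (E)-styryl alkene and completes the triene.

Step 17
Reactants: 26 [(1E,3E,5E)-5-ethyl-6-iodo-3-methylhexa-1,3,5-trien-1-yl]benzene
Product: 28 tributyl[(1E,3E,5E)-2-ethyl-4-methyl-6-phenylhexa-1,3,5-trien-1-yl]stannane, via alkenyllithium 27 (not isolated)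
Conditions: t-BuLi (2.1 equiv), Et2O, −78 °C; then Bu3SnCl, −78 °C to rt
Reagents that add atoms: tributyltin chloride, CCCC[Sn](Cl)(CCCC)CCCC
Why: Iodine–lithium exchange at −78 °C is faster than any addition to the triene and retains the alkene geometry; the alkenyllithium is trapped by the tin chloride.

**Key step**

Step 18
Reactants: 16 (2E,4Z,6R,7E)-8-iodo-2,4,6-trimethylnona-2,4,7-trienoic acid; 28 tributyl[(1E,3E,5E)-2-ethyl-4-methyl-6-phenylhexa-1,3,5-trien-1-yl]stannane
Product: 30 (1R,3aR,4R,5S,7aS)-5-ethyl-1,3,4,7-tetramethyl-5-[(1E,3E)-2-methyl-4-phenylbuta-1,3-dien-1-yl]-3a,4,5,7a-tetrahydro-1H-indene-4-carboxylic acid, via hexaene acid 29 (not isolated)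
Conditions: Pd2(dba)3 (5 mol%), AsPh3 (40 mol%), CuI (20 mol%), DMF, 25 °C, dark; then toluene, BHT, 80 °C, same flask
Reagents that add atoms: none
Why: Oxidative addition of the C–I bond of 16 to zerovalent palladium, transmetalation from tin and reductive elimination join C6 and C7 with retention of both alkene geometries, and the (7E,9E)-diene of hexaene 29 then adds across the (2E)-enoic acid in a concerted, suprafacial [4+2] cycloaddition; the closest known reaction type is the domino Stille coupling/intramolecular Diels–Alder reaction. The cyclohexene ring closes by the cycloaddition itself (bonds C4–C5 and C3a–C7a), and the cyclopentene ring closes as the tether ring of a type 1 intramolecular Diels–Alder reaction, its (Z)-alkene holding diene and dienophile within reach. C4 and C5 follow from the alkene geometries: the (E)-enoic acid puts the carboxyl group cis to H3a, and the (E)-configured diene terminus puts the dienyl chain (outside) cis to the carboxyl group and the ethyl group (inside) cis to H7a. C3a and C7a follow from the endo transition state (carboxyl group under the diene, tether exo), which gives the trans ring fusion. The face of the diene is chosen by C1: 1,3-allylic strain with the C7 methyl group keeps H1 in the diene plane, so the tether reaches the dienophile on one face only and the C1 methyl group ends cis to H7a. The step needs endo over exo selectivity and one diene out of three; secondary orbital overlap of the conjugated acid should favour endo, and only this diene–dienophile pair is linked by a three-atom tether that can close a five-membered ring.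

**Compound list**

1 | methyl (R)-3-hydroxy-2-methylpropanoate | COC(=O)[C@H](C)CO | starting material
2 | methyl (R)-3-[(tert-butyldimethylsilyl)oxy]-2-methylpropanoate | COC(=O)[C@H](C)CO[Si](C)(C)C(C)(C)C | intermediate
3 | (R)-3-[(tert-butyldimethylsilyl)oxy]-2-methylpropanal | O=C[C@H](C)CO[Si](C)(C)C(C)(C)C | intermediate (not isolated)
4 | (S)-tert-butyldimethyl[(2-methylbut-3-yn-1-yl)oxy]silane | C#C[C@H](C)CO[Si](C)(C)C(C)(C)C | intermediate
5 | lithium acetylide of 4 | [Li]C#C[C@H](C)CO[Si](C)(C)C(C)(C)C | intermediate (not isolated)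
6 | (S)-tert-butyldimethyl[(2-methylpent-3-yn-1-yl)oxy]silane | CC#C[C@H](C)CO[Si](C)(C)C(C)(C)C | intermediate
7 | chlorobis(cyclopentadienyl)[(2E,4S)-5-[(tert-butyldimethylsilyl)oxy]-4-methylpent-2-en-2-yl]zirconium | Cl[Zr](C1C=CC=C1)(C1C=CC=C1)/C(C)=C/[C@H](C)CO[Si](C)(C)C(C)(C)C | intermediate (not isolated)
8 | tert-butyl{[(2S,3E)-4-iodo-2-methylpent-3-en-1-yl]oxy}dimethylsilane | I/C(C)=C/[C@H](C)CO[Si](C)(C)C(C)(C)C | intermediate
9 | (2S,3E)-4-iodo-2-methylpent-3-en-1-ol | I/C(C)=C/[C@H](C)CO | intermediate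
10 | (2S,3E)-4-iodo-2-methylpent-3-enal | I/C(C)=C/[C@H](C)C=O | intermediate
11 | ethyl (2Z,4R,5E)-6-iodo-2,4-dimethylhepta-2,5-dienoate | I/C(C)=C/[C@H](C)/C=C(C)\C(=O)OCC | intermediate
12 | (2Z,4R,5E)-6-iodo-2,4-dimethylhepta-2,5-dien-1-ol | I/C(C)=C/[C@H](C)/C=C(C)\CO | intermediate
13 | (2Z,4R,5E)-6-iodo-2,4-dimethylhepta-2,5-dienal | I/C(C)=C/[C@H](C)/C=C(C)\C=O | intermediate (not isolated)
14 | ethyl (2E,4Z,6R,7E)-8-iodo-2,4,6-trimethylnona-2,4,7-trienoate | I/C(C)=C/[C@H](C)/C=C(C)\C=C(/C)C(=O)OCC | intermediate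
15 | lithium (2E,4Z,6R,7E)-8-iodo-2,4,6-trimethylnona-2,4,7-trienoate | [Li+].I/C(C)=C/[C@H](C)/C=C(C)\C=C(/C)C([O-])=O | intermediate (not isolated)
16 | (2E,4Z,6R,7E)-8-iodo-2,4,6-trimethylnona-2,4,7-trienoic acid | I/C(C)=C/[C@H](C)/C=C(C)\C=C(/C)C(=O)O | intermediate
17 | diethyl 2-ethylpropanedioate | CCOC(=O)C(CC)C(=O)OCC | starting material
18 | sodium enolate of 17 | [Na+].CCOC(=O)[C-](CC)C(=O)OCC | intermediate (not isolated)
19 | diethyl 2-(diiodomethyl)-2-ethylpropanedioate | CCOC(=O)C(CC)(C(I)I)C(=O)OCC | intermediate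
20 | dipotassium 2-(diiodomethyl)-2-ethylpropanedioate | [K+].[K+].CCC(C(I)I)(C([O-])=O)C([O-])=O | intermediate (not isolated)
21 | potassium (2E)-2-ethyl-3-iodoprop-2-enoate | [K+].[O-]C(=O)/C(CC)=C/I | intermediate (not isolated)
22 | (2E)-2-ethyl-3-iodoprop-2-enoic acid | OC(=O)/C(CC)=C/I | intermediate
23 | (2E)-2-ethyl-3-iodoprop-2-en-1-ol | OC/C(CC)=C/I | intermediate
24 | (2E)-2-ethyl-3-iodoprop-2-enal | O=C/C(CC)=C/I | intermediate
25 | (2E,4E)-4-ethyl-5-iodo-2-methylpenta-2,4-dienal | O=C/C(C)=C/C(CC)=C/I | intermediate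
26 | [(1E,3E,5E)-5-ethyl-6-iodo-3-methylhexa-1,3,5-trien-1-yl]benzene | I/C=C(CC)/C=C(C)/C=C/c1ccccc1 | intermediate
27 | [(1E,3E,5E)-2-ethyl-4-methyl-6-phenylhexa-1,3,5-trien-1-yl]lithium | [Li]/C=C(CC)/C=C(C)/C=C/c1ccccc1 | intermediate (not isolated)
28 | tributyl[(1E,3E,5E)-2-ethyl-4-methyl-6-phenylhexa-1,3,5-trien-1-yl]stannane | CCCC[Sn](CCCC)(CCCC)/C=C(CC)/C=C(C)/C=C/c1ccccc1 | intermediate
29 | (2E,4Z,6S,7E,9E,11E,13E)-10-ethyl-2,4,6,8,12-pentamethyl-14-phenyltetradeca-2,4,7,9,11,13-hexaenoic acid | c1ccccc1/C=C/C(C)=C/C(CC)=C/C(C)=C/[C@H](C)/C=C(C)\C=C(/C)C(=O)O | intermediate (not isolated)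
30 | (1R,3aR,4R,5S,7aS)-5-ethyl-1,3,4,7-tetramethyl-5-[(1E,3E)-2-methyl-4-phenylbuta-1,3-dien-1-yl]-3a,4,5,7a-tetrahydro-1H-indene-4-carboxylic acid | CC[C@]1(/C=C(C)/C=C/c2ccccc2)C=C(C)[C@H]2[C@H](C)C=C(C)[C@@H]2[C@@]1(C)C(=O)O | target

**Count and risks**

Total: 18 steps. Longest linear sequence: 11 steps (steps 1–10, then step 18).

Steps most likely to fail:

1. Step 18. Transmetalation between two trisubstituted alkenyl partners may be slow, so that protodestannylation and homocoupling compete. After coupling, the cycloaddition may leak through the exo transition state, or the doubly allylic H6 of 29 may undergo a 1,5-hydrogen shift, or the tether alkene may isomerise from Z to E while palladium, tin halide and free acid are present. Fallback, from 16 back to 30: the two events are separated and the dienophile is activated as an ester. Acid 16 is esterified with 2-(trimethylsilyl)ethanol (EDC, DMAP) to 2-(trimethylsilyl)ethyl (2E,4Z,6R,7E)-8-iodo-2,4,6-trimethylnona-2,4,7-trienoate F1. Stille coupling of F1 with 28 at 25 °C gives 2-(trimethylsilyl)ethyl (2E,4Z,6S,7E,9E,11E,13E)-10-ethyl-2,4,6,8,12-pentamethyl-14-phenyltetradeca-2,4,7,9,11,13-hexaenoate F2, which is isolated. Me2AlCl in CH2Cl2 at −78 to −20 °C then promotes the Diels–Alder reaction, with the Lewis acid on the ester expected to raise the endo preference, and gives 2-(trimethylsilyl)ethyl (1R,3aR,4R,5S,7aS)-5-ethyl-1,3,4,7-tetramethyl-5-[(1E,3E)-2-methyl-4-phenylbuta-1,3-dien-1-yl]-3a,4,5,7a-tetrahydro-1H-indene-4-carboxylate F3. Bu4NF in THF cleaves the silylethyl ester by attack at silicon, which does not depend on access to the hindered carbonyl group, and gives 30.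

2. Step 7. The phosphonate anion may deprotonate aldehyde 10 at its doubly activated α-position, which would epimerise the stereocentre and move the alkene into conjugation; Z selectivity may also be incomplete. Fallback, from 9 back to 12: the polarity is reversed so that no aldehyde is made. Alcohol 9 is converted (I2, PPh3, imidazole) into (2E,4S)-2,5-diiodo-4-methylpent-2-ene F4. PPh3 in MeCN at 80 °C displaces only the primary iodide and gives [(2S,3E)-4-iodo-2-methylpent-3-en-1-yl]triphenylphosphonium iodide F5. NaN(SiMe3)2 in THF at −78 °C gives [(2S,3E)-4-iodo-2-methylpent-3-en-1-ylidene]triphenyl-λ5-phosphane F6, in which the stereocentre is β to phosphorus and not acidic. Its Wittig reaction with 1-[(tert-butyldimethylsilyl)oxy]propan-2-one (non-stabilised ylide with an α-silyloxy ketone, a Z-selective combination) should give tert-butyl{[(2Z,4R,5E)-6-iodo-2,4-dimethylhepta-2,5-dien-1-yl]oxy}dimethylsilane F7. CSA in MeOH removes the silyl group and gives 12.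

3. Step 17. t-BuLi may add to the conjugated triene, the alkenyllithium may be protonated before trapping, and the trienylstannane may lose tin on purification. Fallback, from 23 back to 28: tin is introduced on the small building block without an organolithium. Alcohol 23 with hexabutylditin and PdCl2(PPh3)2 in THF gives (2E)-2-ethyl-3-(tributylstannyl)prop-2-en-1-ol F8. MnO2 gives (2E)-2-ethyl-3-(tributylstannyl)prop-2-enal F9. Wittig reaction with 2-(triphenyl-λ5-phosphanylidene)propanal gives (2E,4E)-4-ethyl-2-methyl-5-(tributylstannyl)penta-2,4-dienal F10. Horner–Wadsworth–Emmons reaction with diethyl benzylphosphonate and NaH gives 28.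

**Further compounds**

F1 | step 18 | 2-(trimethylsilyl)ethyl (2E,4Z,6R,7E)-8-iodo-2,4,6-trimethylnona-2,4,7-trienoate | I/C(C)=C/[C@H](C)/C=C(C)\C=C(/C)C(=O)OCC[Si](C)(C)C
F2 | step 18 | 2-(trimethylsilyl)ethyl (2E,4Z,6S,7E,9E,11E,13E)-10-ethyl-2,4,6,8,12-pentamethyl-14-phenyltetradeca-2,4,7,9,11,13-hexaenoate | c1ccccc1/C=C/C(C)=C/C(CC)=C/C(C)=C/[C@H](C)/C=C(C)\C=C(/C)C(=O)OCC[Si](C)(C)C
F3 | step 18 | 2-(trimethylsilyl)ethyl (1R,3aR,4R,5S,7aS)-5-ethyl-1,3,4,7-tetramethyl-5-[(1E,3E)-2-methyl-4-phenylbuta-1,3-dien-1-yl]-3a,4,5,7a-tetrahydro-1H-indene-4-carboxylate | CC[C@]1(/C=C(C)/C=C/c2ccccc2)C=C(C)[C@H]2[C@H](C)C=C(C)[C@@H]2[C@@]1(C)C(=O)OCC[Si](C)(C)C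
F4 | step 7 | (2E,4S)-2,5-diiodo-4-methylpent-2-ene | I/C(C)=C/[C@H](C)CI
F5 | step 7 | [(2S,3E)-4-iodo-2-methylpent-3-en-1-yl]triphenylphosphonium iodide | [I-].I/C(C)=C/[C@H](C)C[P+](c1ccccc1)(c1ccccc1)c1ccccc1
F6 | step 7 | [(2S,3E)-4-iodo-2-methylpent-3-en-1-ylidene]triphenyl-λ5-phosphane | I/C(C)=C/[C@H](C)C=P(c1ccccc1)(c1ccccc1)c1ccccc1
F7 | step 7 | tert-butyl{[(2Z,4R,5E)-6-iodo-2,4-dimethylhepta-2,5-dien-1-yl]oxy}dimethylsilane | I/C(C)=C/[C@H](C)/C=C(C)\CO[Si](C)(C)C(C)(C)C
F8 | step 17 | (2E)-2-ethyl-3-(tributylstannyl)prop-2-en-1-ol | CCCC[Sn](CCCC)(CCCC)/C=C(CC)/CO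
F9 | step 17 | (2E)-2-ethyl-3-(tributylstannyl)prop-2-enal | CCCC[Sn](CCCC)(CCCC)/C=C(CC)/C=O
F10 | step 17 | (2E,4E)-4-ethyl-2-methyl-5-(tributylstannyl)penta-2,4-dienal | CCCC[Sn](CCCC)(CCCC)/C=C(CC)/C=C(C)/C=O
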